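The carbocycle (C4a–C5–C6–C7–C8–C8a) is cut into two three-carbon halves that are both electrophilic by nature. C8 and C4a stand 1,3 to each other and are handled as the two carbonyl carbons of a cyclohexane-1,3-dione; C7 and C5 are the ketone carbon and the oxirane CH2 of a small epoxy ketone that already holds the C6 oxygen. Twofold polarity reversal (a dilithiated bis-dithiane) unites the halves in one [3+3] annulation: carbonyl addition makes C8–C7, oxirane opening makes C4a–C5, and C6 controls C7. The dione is then annulated to the pyran ring (C1 by Stille, C3/C4 by Sonogashira coupling and 6-endo cyclisation), and the aryl ester is attached last.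

Key step: step 3

Remark: atom labels are those of the 1H-isochromene core of the target (C1, O2, C3, C4, C4a, C5–C8, C8a); compounds 4 and 13 are taken as purchasable.

Step 1
Reactants: 1 rac-but-3-en-2-ol
Product: 2 (2R,3S)-3,4-epoxybutan-2-ol
Conditions: Ti(OiPr)4 (cat.), D-(−)-diisopropyl tartrate (cat.), t-BuOOH (0.55 equiv), 4 Å sieves, CH2Cl2, −20 °C
Reagents that add atoms: tert-butyl hydroperoxide, CC(C)(C)OO
Why: In this Sharpless kinetic resolution the (R)-alcohol should be epoxidised fast with D-(−)-tartrate to the erythro epoxy alcohol, which fixes the oxirane stereocentre (later C6) as S while the slow (S)-alcohol stays behind.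

Step 2
Reactants: 2 (2R,3S)-3,4-epoxybutan-2-ol
Product: 3 (S)-1-(oxiran-2-yl)ethan-1-one
Conditions: (n-Pr)4N[RuO4] (cat.), N-methylmorpholine N-oxide, 4 Å sieves, CH2Cl2, 0 °C to rt
Reagents that add atoms: none
Why: Ley–Griffith oxidation of the secondary alcohol under neutral conditions should give the methyl ketone without touching the oxirane or its stereocentre.

Step 3
Reactants: 3 (S)-1-(oxiran-2-yl)ethan-1-one; 4 bis(1,3-dithian-2-yl)methane
Product: 7 (5S,6R)-5,6-dihydroxy-6-methylcyclohexane-1,3-dione bis(propane-1,3-diyl dithioketal), via dilithiated bis-dithiane 5 (not isolated), via lithium alkoxide mono-adduct 6 (not isolated)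
Conditions: 4 (1.2 equiv), n-BuLi (2.4 equiv), THF, −30 °C; 3 added slowly at −78 °C; then HMPA, −78 to 0 °C; aq. NH4Cl
Reagents that add atoms: none
Why: Twofold deprotonation turns 4 into a 1,3-diacyl dianion equivalent; at −78 °C one carbanion should add to the ketone of 3 (C8–C7), and on warming with HMPA the second should open the oxirane of alkoxide 6 at its CH2 (C4a–C5). Both events are standard 2-lithio-1,3-dithiane chemistry (Corey–Seebach carbonyl addition and epoxide alkylation), combined here as a [3+3] annulation of a 1,3-dinucleophile with a 1,3-dielectrophile. The cyclohexane ring closes in the second event by 6-endo-tet attack on the primary oxirane carbon. C7 is set by the oxirane stereocentre: in the lithium-bridged conformer (carbonyl O syn to oxirane O) the carbanion should enter anti to the oxirane CH2, the sense known from erythro-selective hydride additions to epoxy ketones, which gives the R carbinol and hence the trans-diol, while C6 is carried over untouched. The step needs 6-endo over 5-exo opening (C5 is primary, C6 is flanked by the fully substituted C7), a single carbonyl addition per dianion (slow addition of 3 to excess 5) and no oxirane migration (lithium alkoxide in THF at low temperature).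

Step 4
Reactants: 7 (5S,6R)-5,6-dihydroxy-6-methylcyclohexane-1,3-dione bis(propane-1,3-diyl dithioketal)
Product: 8 (5S,6R)-5-[(tert-butyldimethylsilyl)oxy]-6-hydroxy-6-methylcyclohexane-1,3-dione bis(propane-1,3-diyl dithioketal)
Conditions: TBSOTf, 2,6-lutidine, CH2Cl2, −78 °C
Reagents that add atoms: tert-butyldimethylsilyl triflate, CC(C)(C)[Si](C)(C)OS(=O)(=O)C(F)(F)F
Why: Silylation should occur only at the secondary C6 hydroxyl, because the tertiary C7 hydroxyl is shielded by the adjacent spiro dithiane.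

Step 5
Reactants: 8 (5S,6R)-5-[(tert-butyldimethylsilyl)oxy]-6-hydroxy-6-methylcyclohexane-1,3-dione bis(propane-1,3-diyl dithioketal)
Product: 9 (5S,6R)-5-[(tert-butyldimethylsilyl)oxy]-6-hydroxy-6-methylcyclohexane-1,3-dione
Conditions: Hg(ClO4)2, CaCO3, THF/H2O, 0 °C to rt
Reagents that add atoms: water, O
Why: Thiophilic mercury-assisted hydrolysis should unveil both carbonyls (C4a and C8) of the 1,3-dione, the CaCO3 buffer keeping the silyl ether intact.

Step 6
Reactants: 9 (5S,6R)-5-[(tert-butyldimethylsilyl)oxy]-6-hydroxy-6-methylcyclohexane-1,3-dione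
Product: 11 (4R,5S)-5-[(tert-butyldimethylsilyl)oxy]-4-hydroxy-2-iodo-4-methyl-3-oxocyclohex-1-en-1-yl 4-methylbenzenesulfonate, via 2-iodo dione enol 10 (not isolated)
Conditions: N-iodosuccinimide, CH2Cl2, 0 °C, dark; then Et3N, TsCl, 0 °C
Reagents that add atoms: N-iodosuccinimide, O=C1CCC(=O)N1I; 4-toluenesulfonyl chloride, Cc1ccc(cc1)S(Cl)(=O)=O
Why: Electrophilic iodination of the enolised dione at C8a, then O-sulfonylation of the less hindered enol oxygen (on C4a, remote from the quaternary C7), should give two sp2 leaving groups of clearly different reactivity.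

Step 7
Reactants: 11 (4R,5S)-5-[(tert-butyldimethylsilyl)oxy]-4-hydroxy-2-iodo-4-methyl-3-oxocyclohex-1-en-1-yl 4-methylbenzenesulfonate
Product: 12 (4R,5S)-5-[(tert-butyldimethylsilyl)oxy]-4-hydroxy-2-(hydroxymethyl)-4-methyl-3-oxocyclohex-1-en-1-yl 4-methylbenzenesulfonate
Conditions: Bu3SnCH2OH, Pd(PPh3)4 (cat.), 1,4-dioxane, 80 °C
Reagents that add atoms: (tributylstannyl)methanol, CCCC[Sn](CO)(CCCC)CCCC
Why: Stille coupling should take place at the C–I bond, which adds to zerovalent palladium far faster than the vinylogous sulfonate, and installs C1 at the alcohol oxidation level.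

Step 8
Reactants: 12 (4R,5S)-5-[(tert-butyldimethylsilyl)oxy]-4-hydroxy-2-(hydroxymethyl)-4-methyl-3-oxocyclohex-1-en-1-yl 4-methylbenzenesulfonate; 13 (E)-pent-3-en-1-yne
Product: 15 (6S,7R)-6-[(tert-butyldimethylsilyl)oxy]-7-hydroxy-7-methyl-3-[(1E)-prop-1-en-1-yl]-6,7-dihydro-1H-isochromen-8(5H)-one, via enynol 14 (not isolated)
Conditions: 13 (excess), PdCl2(PPh3)2 (cat.), CuI (cat.), Et3N, DMF, 50 °C, sealed vessel
Reagents that add atoms: none
Why: Sonogashira coupling at the activated enol tosylate should give enynone 14, whose primary alcohol then adds to the alkyne terminus C3 (the δ position of the dienynone) in a copper-assisted 6-endo-dig cyclisation that closes the pyran ring with the E-propenyl group intact.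

Step 9
Reactants: 16 2,4-dihydroxy-6-methylbenzaldehyde
Product: 17 2-hydroxy-6-methyl-4-[(triisopropylsilyl)oxy]benzaldehyde
Conditions: i-Pr3SiCl, imidazole, DMF, 0 °C
Reagents that add atoms: triisopropylsilyl chloride, CC(C)[Si](Cl)(C(C)C)C(C)C
Why: The C4 hydroxyl should be silylated selectively, because the C2 hydroxyl is hydrogen-bonded to the aldehyde and more hindered.

Step 10
Reactants: 17 2-hydroxy-6-methyl-4-[(triisopropylsilyl)oxy]benzaldehyde
Product: 18 2-methoxy-6-methyl-4-[(triisopropylsilyl)oxy]benzaldehyde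
Conditions: MeI, K2CO3, acetone, reflux
Reagents that add atoms: iodomethane, CI
Why: Williamson O-methylation of the remaining phenol should proceed while the aryl triisopropylsilyl ether survives carbonate in acetone.

Step 11
Reactants: 18 2-methoxy-6-methyl-4-[(triisopropylsilyl)oxy]benzaldehyde
Product: 19 2-methoxy-6-methyl-4-[(triisopropylsilyl)oxy]benzoic acid
Conditions: NaClO2, NaH2PO4, 2-methylbut-2-ene, t-BuOH/H2O, rt
Reagents that add atoms: sodium chlorite, [Na+].[O-]Cl=O
Why: Pinnick oxidation should convert the hindered, electron-rich aldehyde into the acid, the alkene scavenging hypochlorite so that the arene is not chlorinated.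

Step 12
Reactants: 15 (6S,7R)-6-[(tert-butyldimethylsilyl)oxy]-7-hydroxy-7-methyl-3-[(1E)-prop-1-en-1-yl]-6,7-dihydro-1H-isochromen-8(5H)-one; 19 2-methoxy-6-methyl-4-[(triisopropylsilyl)oxy]benzoic acid
Product: 21 (6S,7R)-6-[(tert-butyldimethylsilyl)oxy]-7-methyl-8-oxo-3-[(1E)-prop-1-en-1-yl]-5,6,7,8-tetrahydro-1H-isochromen-7-yl 2-methoxy-6-methyl-4-[(triisopropylsilyl)oxy]benzoate, via aroyl chloride 20 (not isolated)
Conditions: 19, 1-chloro-N,N,2-trimethylprop-1-en-1-amine, CH2Cl2, 0 °C to rt; separately 15, LiN(SiMe3)2 (1.0 equiv), THF, −78 °C; then 20, −78 to 0 °C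
Reagents that add atoms: none
Why: The lithium alkoxide of the tertiary α-ketol (O–H is removed far faster than C5–H) should be acylated by the electron-rich aroyl chloride, which is made under neutral conditions so that the aryl silyl ether survives; C7 is not touched and keeps its configuration.

Step 13
Reactants: 21 (6S,7R)-6-[(tert-butyldimethylsilyl)oxy]-7-methyl-8-oxo-3-[(1E)-prop-1-en-1-yl]-5,6,7,8-tetrahydro-1H-isochromen-7-yl 2-methoxy-6-methyl-4-[(triisopropylsilyl)oxy]benzoate
Product: 22 (6S,7R)-6-hydroxy-7-methyl-8-oxo-3-[(1E)-prop-1-en-1-yl]-5,6,7,8-tetrahydro-1H-isochromen-7-yl 4-hydroxy-2-methoxy-6-methylbenzoate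
Conditions: HF·pyridine, pyridine/THF, 0 °C to rt
Reagents that add atoms: none
Why: Fluoride cleavage of the alkyl and aryl silyl ethers under mildly acidic conditions should free both hydroxyls without acyl migration from the hindered tertiary ester or damage to the dienol ether.

Compound list
1 | rac-but-3-en-2-ol | CC(O)C=C | starting material
2 | (2R,3S)-3,4-epoxybutan-2-ol | C[C@@H](O)[C@@H]1CO1 | intermediate
3 | (S)-1-(oxiran-2-yl)ethan-1-one | CC(=O)[C@@H]1CO1 | intermediate
4 | bis(1,3-dithian-2-yl)methane | C(C1SCCCS1)C1SCCCS1 | starting material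
5 | 2,2'-methylenebis(2-lithio-1,3-dithiane) | [Li]C1(CC2([Li])SCCCS2)SCCCS1 | intermediate
6 | lithium (1R)-1-{2-[(2-lithio-1,3-dithian-2-yl)methyl]-1,3-dithian-2-yl}-1-[(2S)-oxiran-2-yl]ethan-1-olate | C(C1([Li])SCCCS1)C1(SCCCS1)[C@](C)(O[Li])[C@@H]1CO1 | intermediate
7 | (5S,6R)-5,6-dihydroxy-6-methylcyclohexane-1,3-dione bis(propane-1,3-diyl dithioketal) (trans-diol) | C12(SCCCS1)[C@](C)(O)[C@@H](O)CC1(SCCCS1)C2 | intermediate
8 | (5S,6R)-5-[(tert-butyldimethylsilyl)oxy]-6-hydroxy-6-methylcyclohexane-1,3-dione bis(propane-1,3-diyl dithioketal) | C12(SCCCS1)[C@](C)(O)[C@@H](O[Si](C)(C)C(C)(C)C)CC1(SCCCS1)C2 | intermediate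
9 | (5S,6R)-5-[(tert-butyldimethylsilyl)oxy]-6-hydroxy-6-methylcyclohexane-1,3-dione | O=C1[C@](C)(O)[C@@H](O[Si](C)(C)C(C)(C)C)CC(=O)C1 | intermediate
10 | (5S,6R)-5-[(tert-butyldimethylsilyl)oxy]-3,6-dihydroxy-2-iodo-6-methylcyclohex-2-en-1-one (enol of the 2-iodo dione) | O=C1[C@](C)(O)[C@@H](O[Si](C)(C)C(C)(C)C)CC(O)=C1I | intermediate
11 | (4R,5S)-5-[(tert-butyldimethylsilyl)oxy]-4-hydroxy-2-iodo-4-methyl-3-oxocyclohex-1-en-1-yl 4-methylbenzenesulfonate | O=C1[C@](C)(O)[C@@H](O[Si](C)(C)C(C)(C)C)CC(OS(=O)(=O)c2ccc(C)cc2)=C1I | intermediate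
12 | (4R,5S)-5-[(tert-butyldimethylsilyl)oxy]-4-hydroxy-2-(hydroxymethyl)-4-methyl-3-oxocyclohex-1-en-1-yl 4-methylbenzenesulfonate | O=C1[C@](C)(O)[C@@H](O[Si](C)(C)C(C)(C)C)CC(OS(=O)(=O)c2ccc(C)cc2)=C1CO | intermediate
13 | (E)-pent-3-en-1-yne | C#C/C=C/C | starting material
14 | (5S,6R)-5-[(tert-butyldimethylsilyl)oxy]-6-hydroxy-2-(hydroxymethyl)-6-methyl-3-[(3E)-pent-3-en-1-yn-1-yl]cyclohex-2-en-1-one | O=C1[C@](C)(O)[C@@H](O[Si](C)(C)C(C)(C)C)CC(C#C/C=C/C)=C1CO | intermediate
15 | (6S,7R)-6-[(tert-butyldimethylsilyl)oxy]-7-hydroxy-7-methyl-3-[(1E)-prop-1-en-1-yl]-6,7-dihydro-1H-isochromen-8(5H)-one | C/C=C/C1=CC2=C(CO1)C(=O)[C@](C)(O)[C@@H](O[Si](C)(C)C(C)(C)C)C2 | intermediate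
16 | 2,4-dihydroxy-6-methylbenzaldehyde | Cc1cc(O)cc(O)c1C=O | starting material
17 | 2-hydroxy-6-methyl-4-[(triisopropylsilyl)oxy]benzaldehyde | Cc1cc(O[Si](C(C)C)(C(C)C)C(C)C)cc(O)c1C=O | intermediate
18 | 2-methoxy-6-methyl-4-[(triisopropylsilyl)oxy]benzaldehyde | Cc1cc(O[Si](C(C)C)(C(C)C)C(C)C)cc(OC)c1C=O | intermediate
19 | 2-methoxy-6-methyl-4-[(triisopropylsilyl)oxy]benzoic acid | Cc1cc(O[Si](C(C)C)(C(C)C)C(C)C)cc(OC)c1C(=O)O | intermediate
20 | 2-methoxy-6-methyl-4-[(triisopropylsilyl)oxy]benzoyl chloride | Cc1cc(O[Si](C(C)C)(C(C)C)C(C)C)cc(OC)c1C(Cl)=O | intermediate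
21 | (6S,7R)-6-[(tert-butyldimethylsilyl)oxy]-7-methyl-8-oxo-3-[(1E)-prop-1-en-1-yl]-5,6,7,8-tetrahydro-1H-isochromen-7-yl 2-methoxy-6-methyl-4-[(triisopropylsilyl)oxy]benzoate | C/C=C/C1=CC2=C(CO1)C(=O)[C@](C)(OC(=O)c1c(C)cc(O[Si](C(C)C)(C(C)C)C(C)C)cc1OC)[C@@H](O[Si](C)(C)C(C)(C)C)C2 | intermediate
22 | (6S,7R)-6-hydroxy-7-methyl-8-oxo-3-[(1E)-prop-1-en-1-yl]-5,6,7,8-tetrahydro-1H-isochromen-7-yl 4-hydroxy-2-methoxy-6-methylbenzoate | C/C=C/C1=CC2=C(CO1)C(=O)[C@](C)(OC(=O)c1c(C)cc(O)cc1OC)[C@@H](O)C2 | target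

Total step count: 13. Longest linear sequence: 10 steps (steps 1–8, 12 and 13).

Steps most likely to fail

Step 3. The carbonyl addition may take the other ketone face (entry anti to the oxirane C–O bond instead of the lithium-bridged mode), which would give the cis-diol. In that case the oxirane stereocentre is used only to set C7, and C6 is re-set by a hydroxyl-directed reduction. The fallback sets out from 1 and 4: kinetic resolution of 1 with L-(+)-diisopropyl tartrate gives (2S,3R)-3,4-epoxybutan-2-ol F1, and oxidation as in step 2 gives (R)-1-(oxiran-2-yl)ethan-1-one F2. Annulation with 4 under the step 3 conditions then gives the (5R,6R) cis-diol bis-dithioketal F3. Oxidation of its secondary alcohol with SO3·pyridine/DMSO/Et3N gives the α-hydroxy ketone F4. Reduction with Me4N[BH(OAc)3] in MeCN/AcOH delivers hydride from the face of the C7 hydroxyl and comes back to the route at the trans-diol 7.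

Step 12. Acylation of the hindered tertiary alkoxide may be slow, leaving time for deprotonation at C5 with β-elimination of the silyloxy group, or for attack of the acylating agent on the dienol ether carbon. The fallback esterifies earlier and without base; it sets out from 11 and uses 20. Treating 11 with 20, AgOSO2CF3 and 2,6-di-tert-butylpyridine in CH2Cl2 (acylium ion acylation) gives the aryl ester of the iodo enol tosylate F5. Stille coupling as in step 7 gives the hydroxymethyl ester F6. Sonogashira coupling with 13 as in step 8 gives the enynol ester F7, which closes to the pyran and comes back to the route at 21.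

Step 7. Oxidative addition may not discriminate cleanly between the C–I bond and the vinylogous sulfonate, or the C–I bond may simply be reduced. The fallback consumes the sulfonate before any iodine is present; it sets out from 9. TsCl/Et3N gives the iodine-free enol tosylate F8, and Sonogashira coupling with 13 gives the enynone F9. Iodination at C8a with I2/pyridine (addition–elimination of pyridine) gives the α-iodo enynone F10. Stille coupling with (tributylstannyl)methanol then gives 14, which closes under CuI/Et3N and comes back to the route at 15.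

Further compounds
F1 | step 3 | (2S,3R)-3,4-epoxybutan-2-ol | C[C@H](O)[C@H]1CO1
F2 | step 3 | (R)-1-(oxiran-2-yl)ethan-1-one | CC(=O)[C@H]1CO1
F3 | step 3 | (5R,6R)-5,6-dihydroxy-6-methylcyclohexane-1,3-dione bis(propane-1,3-diyl dithioketal) (cis-diol) | C12(SCCCS1)[C@](C)(O)[C@H](O)CC1(SCCCS1)C2
F4 | step 3 | (R)-2-hydroxy-2-methylcyclohexane-1,3,5-trione 3,5-bis(propane-1,3-diyl dithioketal) | C12(SCCCS1)[C@](C)(O)C(=O)CC1(SCCCS1)C2
F5 | step 12 | (1R,6S)-6-[(tert-butyldimethylsilyl)oxy]-3-iodo-1-methyl-2-oxo-4-(tosyloxy)cyclohex-3-en-1-yl 2-methoxy-6-methyl-4-[(triisopropylsilyl)oxy]benzoate | O=C1[C@](C)(OC(=O)c2c(C)cc(O[Si](C(C)C)(C(C)C)C(C)C)cc2OC)[C@@H](O[Si](C)(C)C(C)(C)C)CC(OS(=O)(=O)c2ccc(C)cc2)=C1I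
F6 | step 12 | (1R,6S)-6-[(tert-butyldimethylsilyl)oxy]-3-(hydroxymethyl)-1-methyl-2-oxo-4-(tosyloxy)cyclohex-3-en-1-yl 2-methoxy-6-methyl-4-[(triisopropylsilyl)oxy]benzoate | O=C1[C@](C)(OC(=O)c2c(C)cc(O[Si](C(C)C)(C(C)C)C(C)C)cc2OC)[C@@H](O[Si](C)(C)C(C)(C)C)CC(OS(=O)(=O)c2ccc(C)cc2)=C1CO
F7 | step 12 | (1R,6S)-6-[(tert-butyldimethylsilyl)oxy]-3-(hydroxymethyl)-1-methyl-2-oxo-4-[(3E)-pent-3-en-1-yn-1-yl]cyclohex-3-en-1-yl 2-methoxy-6-methyl-4-[(triisopropylsilyl)oxy]benzoate | O=C1[C@](C)(OC(=O)c2c(C)cc(O[Si](C(C)C)(C(C)C)C(C)C)cc2OC)[C@@H](O[Si](C)(C)C(C)(C)C)CC(C#C/C=C/C)=C1CO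
F8 | step 7 | (4R,5S)-5-[(tert-butyldimethylsilyl)oxy]-4-hydroxy-4-methyl-3-oxocyclohex-1-en-1-yl 4-methylbenzenesulfonate | O=C1[C@](C)(O)[C@@H](O[Si](C)(C)C(C)(C)C)CC(OS(=O)(=O)c2ccc(C)cc2)=C1
F9 | step 7 | (5S,6R)-5-[(tert-butyldimethylsilyl)oxy]-6-hydroxy-6-methyl-3-[(3E)-pent-3-en-1-yn-1-yl]cyclohex-2-en-1-one | O=C1[C@](C)(O)[C@@H](O[Si](C)(C)C(C)(C)C)CC(C#C/C=C/C)=C1
F10 | step 7 | (5S,6R)-5-[(tert-butyldimethylsilyl)oxy]-6-hydroxy-2-iodo-6-methyl-3-[(3E)-pent-3-en-1-yn-1-yl]cyclohex-2-en-1-one | O=C1[C@](C)(O)[C@@H](O[Si](C)(C)C(C)(C)C)CC(C#C/C=C/C)=C1I
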